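**Retrosynthetic overview**

1. Labels and feature: benzofuran atoms O1, C2, C3, C3a, C4–C7a (ring A is the benzo ring); Ca is the ketone carbon on C4 and Cb the CH stereocentre; ring B is the resorcinol ring (B1 on C3, B6 on Cb), ring C the aryl on C2, ring D the aryl on Cb. Ring D is a 4-hydroxyphenyl group on Cb, so Cb–ring D is a masked para-quinone methide and Ca a masked aryl aldehyde carbon.
2. Key disconnection Ca–Cb: a chiral triazolylidene turns the C4 aldehyde into an acyl anion that adds 1,6 to the quinone methide on B6. This closes the seven-membered ring (Ca, C4, C3a, C3, B1, B6, Cb) and sets Cb in one step.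
3. The quinone methide is not isolated. It is released in the flask from a bench-stable 4-hydroxybenzyl sulfone by the same weak base that forms the carbene; a carbinol would need acid to dehydrate, which the carbene does not tolerate.
4. Precursor: Cb comes from formylation of ring B and addition of a ring D Grignard reagent; ring C from Pd-catalysed C2–H arylation; the furan ring from cyclodehydration of an aryloxy ketone. Methyl ethers carry the acid steps and are then exchanged for silyl ethers; ring D travels as an allyl ether.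
5. Ring order: furan ring (step 2), seven-membered ring (step 12); the four silyl ethers are removed last with KHF2.

Key step: step 12

Assumption: the sense of induction of the new ring closure cannot be predicted with confidence. The two antipodes of the triazolium salt are equally available; the first experiment shows which leads to the (S) ketone, and that is the one used.

Abbreviation: TBS = tert-butyldimethylsilyl, TBSO = tert-butyldimethylsilyloxy.

**Route**

Step 1
Reactants: 1 methyl 3-hydroxy-5-methoxybenzoate; 2 2-bromo-1-(3,5-dimethoxyphenyl)ethan-1-one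
Product: 3 methyl 3-[2-(3,5-dimethoxyphenyl)-2-oxoethoxy]-5-methoxybenzoate
Conditions: K2CO3, acetone, reflux
Reagents that add atoms: none
Why: Williamson ether synthesis, in which the phenoxide of 1 displaces the primary α-bromide of 2 by SN2 and no other acidic or electrophilic site competes under K2CO3.

Step 2
Reactants: 3 methyl 3-[2-(3,5-dimethoxyphenyl)-2-oxoethoxy]-5-methoxybenzoate
Product: 4 methyl 3-(3,5-dimethoxyphenyl)-6-methoxy-1-benzofuran-4-carboxylate
Conditions: Bi(OTf)3 (10 mol%), CH2Cl2, reflux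
Reagents that add atoms: none
Why: Lewis acid-catalysed cyclodehydration of an α-aryloxy ketone (intramolecular Friedel–Crafts hydroxyalkylation, then loss of water) forms the furan ring, with closure expected at the carbon para to the methoxy group, next to the ester, which places the ester on C4.

Step 3
Reactants: 4 methyl 3-(3,5-dimethoxyphenyl)-6-methoxy-1-benzofuran-4-carboxylate; 5 4-bromoanisole
Product: 6 methyl 3-(3,5-dimethoxyphenyl)-6-methoxy-2-(4-methoxyphenyl)-1-benzofuran-4-carboxylate
Conditions: Pd(OAc)2 (5 mol%), PCy3·HBF4 (10 mol%), PivOH (30 mol%), K2CO3, DMA, 110 °C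
Reagents that add atoms: none
Why: Pd-catalysed direct C–H arylation by concerted metalation–deprotonation at C2, the only furan C–H and the most reactive C–H of the benzofuran.

Step 4
Reactants: 6 methyl 3-(3,5-dimethoxyphenyl)-6-methoxy-2-(4-methoxyphenyl)-1-benzofuran-4-carboxylate
Product: 7 methyl 3-(2-formyl-3,5-dimethoxyphenyl)-6-methoxy-2-(4-methoxyphenyl)-1-benzofuran-4-carboxylate
Conditions: POCl3, DMF, 0 to 70 °C; then aq. NaOAc
Reagents that add atoms: N,N-dimethylformamide, CN(C)C=O (formyl carbon); water, O (formyl oxygen)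
Why: Vilsmeier–Haack formylation, in which the chloroiminium ion attacks ring B (two meta-disposed methoxy groups, no acceptor) at B6, ortho to one methoxy group and para to the other, while ring A is deactivated by the ester and ring C has a single donor.

Step 5
Reactants: 7 methyl 3-(2-formyl-3,5-dimethoxyphenyl)-6-methoxy-2-(4-methoxyphenyl)-1-benzofuran-4-carboxylate
Product: 8 methyl 3-(2-formyl-3,5-dihydroxyphenyl)-6-hydroxy-2-(4-hydroxyphenyl)-1-benzofuran-4-carboxylate
Conditions: BBr3 (8 equiv), CH2Cl2, −78 to 0 °C; then MeOH, aq. NaHCO3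
Reagents that add atoms: none
Why: Lewis acid-mediated cleavage of the four aryl methyl ethers, which the methyl ester and formyl group should survive at or below 0 °C with a methanol quench; the exchange is made here because methyl ethers could not be removed mildly from the final epimerisable ketone.

Step 6
Reactants: 8 methyl 3-(2-formyl-3,5-dihydroxyphenyl)-6-hydroxy-2-(4-hydroxyphenyl)-1-benzofuran-4-carboxylate
Product: 9 methyl 3-[2-formyl-3,5-bis(TBSO)phenyl]-6-(TBSO)-2-[4-(TBSO)phenyl]-1-benzofuran-4-carboxylate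
Conditions: TBSCl (6 equiv), imidazole, DMF, rt
Reagents that add atoms: tert-butyldimethylsilyl chloride, CC(C)(C)[Si](C)(C)Cl
Why: Standard silylation of phenols through the N-silylimidazolium ion, in which all four phenols, including the hydrogen-bonded one next to the formyl group, are expected to react with excess reagent in DMF.

Step 7
Reactants: 9 methyl 3-[2-formyl-3,5-bis(TBSO)phenyl]-6-(TBSO)-2-[4-(TBSO)phenyl]-1-benzofuran-4-carboxylate; 10 1-(allyloxy)-4-bromobenzene
Product: 12 methyl 3-{2-[(4-allyloxyphenyl)(hydroxy)methyl]-3,5-bis(TBSO)phenyl}-6-(TBSO)-2-[4-(TBSO)phenyl]-1-benzofuran-4-carboxylate (racemic), via 4-(allyloxy)phenylmagnesium bromide 11 (not isolated)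
Conditions: 10, Mg, THF, rt; then 9, THF, −78 °C; sat. aq. NH4Cl at −78 °C
Reagents that add atoms: none
Why: Grignard addition to the aryl aldehyde, which is far more electrophilic than the hindered peri methyl ester at −78 °C, with a cold quench to prevent 1,5-migration of the B5 silyl group to the magnesium alkoxide; the carbinol centre forms racemic and is erased in step 12.

Step 8
Reactants: 12 methyl 3-{2-[(4-allyloxyphenyl)(hydroxy)methyl]-3,5-bis(TBSO)phenyl}-6-(TBSO)-2-[4-(TBSO)phenyl]-1-benzofuran-4-carboxylate (racemic)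
Product: 13 methyl 3-{2-[(4-allyloxyphenyl)(4-tolylsulfonyl)methyl]-3,5-bis(TBSO)phenyl}-6-(TBSO)-2-[4-(TBSO)phenyl]-1-benzofuran-4-carboxylate (racemic)
Conditions: 4-toluenesulfinic acid (3 equiv, freshly liberated from its sodium salt), CH2Cl2, rt
Reagents that add atoms: 4-toluenesulfinic acid, Cc1ccc(cc1)S(=O)O
Why: SN1 substitution, in which the benzhydrol, doubly activated by the ortho/para silyloxy groups of ring B and the para allyloxy group of ring D, ionises under the weak acid and is captured at sulfur to give the thermodynamically preferred sulfone, while silyl ethers, allyl ether and ester tolerate the sulfinic acid.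

Step 9
Reactants: 13 methyl 3-{2-[(4-allyloxyphenyl)(4-tolylsulfonyl)methyl]-3,5-bis(TBSO)phenyl}-6-(TBSO)-2-[4-(TBSO)phenyl]-1-benzofuran-4-carboxylate (racemic)
Product: 14 [3-{2-[(4-allyloxyphenyl)(4-tolylsulfonyl)methyl]-3,5-bis(TBSO)phenyl}-6-(TBSO)-2-[4-(TBSO)phenyl]-1-benzofuran-4-yl]methanol (racemic)
Conditions: i-Bu2AlH (3 equiv), CH2Cl2, −78 to 0 °C; aq. potassium sodium tartrate
Reagents that add atoms: none
Why: Hydride reduction of the ester to the primary alcohol, in which sulfone, allyl ether and aryl silyl ethers are inert to i-Bu2AlH at low temperature and no phenoxide is present that could expel the sulfinate.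

Step 10
Reactants: 14 [3-{2-[(4-allyloxyphenyl)(4-tolylsulfonyl)methyl]-3,5-bis(TBSO)phenyl}-6-(TBSO)-2-[4-(TBSO)phenyl]-1-benzofuran-4-yl]methanol (racemic)
Product: 15 3-{2-[(4-allyloxyphenyl)(4-tolylsulfonyl)methyl]-3,5-bis(TBSO)phenyl}-6-(TBSO)-2-[4-(TBSO)phenyl]-1-benzofuran-4-carbaldehyde (racemic)
Conditions: Dess–Martin periodinane, CH2Cl2, 0 °C to rt
Reagents that add atoms: none
Why: Dess–Martin oxidation of the primary benzylic alcohol to the aldehyde under non-basic conditions, with no other oxidisable group present.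

Step 11
Reactants: 15 3-{2-[(4-allyloxyphenyl)(4-tolylsulfonyl)methyl]-3,5-bis(TBSO)phenyl}-6-(TBSO)-2-[4-(TBSO)phenyl]-1-benzofuran-4-carbaldehyde (racemic)
Product: 16 3-{2-[(4-hydroxyphenyl)(4-tolylsulfonyl)methyl]-3,5-bis(TBSO)phenyl}-6-(TBSO)-2-[4-(TBSO)phenyl]-1-benzofuran-4-carbaldehyde (racemic)
Conditions: Pd(PPh3)4 (5 mol%), 4-toluenesulfinic acid (1.5 equiv), CH2Cl2, rt
Reagents that add atoms: none
Why: Pd-catalysed deallylation, in which zerovalent palladium ionises the aryl allyl ether to a π-allyl complex that the sulfinic acid captures as allyl tolyl sulfone; the medium stays slightly acidic, so the 4-hydroxybenzyl sulfone does not eliminate and aldehyde and silyl ethers are untouched.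

Step 12
Reactants: 16 3-{2-[(4-hydroxyphenyl)(4-tolylsulfonyl)methyl]-3,5-bis(TBSO)phenyl}-6-(TBSO)-2-[4-(TBSO)phenyl]-1-benzofuran-4-carbaldehyde (racemic)
Product: 18 (S)-tetra-O-TBS hopeafuran (seven-membered ketone; ring A oxygen, both ring B oxygens and ring C oxygen silylated; ring D phenol free; Cb of S configuration), via quinone methide aldehyde 17 (not isolated)
Conditions: cis-2-(pentafluorophenyl)-5a,10b-dihydro-4H,6H-indeno[2,1-b][1,2,4]triazolo[4,3-d][1,4]oxazin-2-ium tetrafluoroborate (15 mol%, using the enantiomer that gives the (S) ketone), K2CO3 (1.05 equiv, powdered), 4 Å molecular sieves, degassed toluene, 0 °C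
Reagents that add atoms: none
Why: Proposed new method: K2CO3 converts the ring D phenol of 16 into its phenoxide, which expels 4-toluenesulfinate by 1,6-elimination to give quinone methide 17, while the triazolylidene adds to the non-enolisable C4 aldehyde to give the Breslow intermediate; its nucleophilic carbon Ca attacks the exocyclic carbon Cb, ring D becomes an aromatic phenoxide (the driving force), and collapse of the tetrahedral intermediate releases the carbene and the ketone with the free 4-hydroxyphenyl group. The closest known reactions are the carbene-catalysed intermolecular 1,6-addition of aryl aldehydes to isolable para-quinone methides giving α,α-diaryl ketones, the asymmetric intramolecular Stetter reaction with this catalyst class, and the base-induced release of quinone methides from hydroxybenzyl sulfones. The seven-membered ring closes in a 7-exo-trig mode, helped by the twisted C3–B1 biaryl bond that holds Ca and Cb close together. The configuration at Cb is controlled by the catalyst: the aminoindane backbone and the N-pentafluorophenyl group shield one face of the Breslow enaminol, so only one face of the prochiral Cb can reach Ca, as at the β-carbon of the acceptor in Stetter reactions. The step needs face selection at Cb, acyl-anion addition in preference to benzoin coupling, carbene addition to Cb or oligomerisation of 17, and no epimerisation of the acidic product; the peri-hindered aldehyde, the intramolecular setting and the slow heterogeneous release of 17 at low concentration serve the first needs, and with 1.05 equiv of K2CO3 only potassium hydrogencarbonate and sulfinate remain at the end, too weak to enolise the ketone.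

Step 13
Reactants: 18 (S)-tetra-O-TBS hopeafuran
Product: 19 hopeafuran, (S) configuration at Cb
Conditions: KHF2 (10 equiv), MeOH, rt
Reagents that add atoms: none
Why: Fluoride-mediated cleavage of the four phenolic silyl ethers with KHF2 in methanol, a weakly acidic medium that should not enolise the α,α-diaryl ketone, so the Cb configuration set in step 12 is kept.

**Compound list**

1 | methyl 3-hydroxy-5-methoxybenzoate | COC(=O)c1cc(O)cc(OC)c1 | starting material
2 | 2-bromo-1-(3,5-dimethoxyphenyl)ethan-1-one | COc1cc(OC)cc(c1)C(=O)CBr | starting material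
3 | methyl 3-[2-(3,5-dimethoxyphenyl)-2-oxoethoxy]-5-methoxybenzoate | COC(=O)c1cc(OC)cc(OCC(=O)c2cc(OC)cc(OC)c2)c1 | intermediate
4 | methyl 3-(3,5-dimethoxyphenyl)-6-methoxy-1-benzofuran-4-carboxylate | COC(=O)c1cc(OC)cc2occ(c12)-c1cc(OC)cc(OC)c1 | intermediate
5 | 4-bromoanisole | COc1ccc(Br)cc1 | starting material
6 | methyl 3-(3,5-dimethoxyphenyl)-6-methoxy-2-(4-methoxyphenyl)-1-benzofuran-4-carboxylate | COC(=O)c1cc(OC)cc2oc(-c3ccc(OC)cc3)c(c12)-c1cc(OC)cc(OC)c1 | intermediate
7 | methyl 3-(2-formyl-3,5-dimethoxyphenyl)-6-methoxy-2-(4-methoxyphenyl)-1-benzofuran-4-carboxylate | COC(=O)c1cc(OC)cc2oc(-c3ccc(OC)cc3)c(c12)-c1cc(OC)cc(OC)c1C=O | intermediate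
8 | methyl 3-(2-formyl-3,5-dihydroxyphenyl)-6-hydroxy-2-(4-hydroxyphenyl)-1-benzofuran-4-carboxylate | COC(=O)c1cc(O)cc2oc(-c3ccc(O)cc3)c(c12)-c1cc(O)cc(O)c1C=O | intermediate
9 | methyl 3-[2-formyl-3,5-bis(TBSO)phenyl]-6-(TBSO)-2-[4-(TBSO)phenyl]-1-benzofuran-4-carboxylate | COC(=O)c1cc(O[Si](C)(C)C(C)(C)C)cc2oc(-c3ccc(O[Si](C)(C)C(C)(C)C)cc3)c(c12)-c1cc(O[Si](C)(C)C(C)(C)C)cc(O[Si](C)(C)C(C)(C)C)c1C=O | intermediate
10 | 1-(allyloxy)-4-bromobenzene | C=CCOc1ccc(Br)cc1 | starting material
11 | 4-(allyloxy)phenylmagnesium bromide | C=CCOc1ccc([Mg]Br)cc1 | intermediate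
12 | racemic carbinol ester: methyl 3-{2-[(4-allyloxyphenyl)(hydroxy)methyl]-3,5-bis(TBSO)phenyl}-6-(TBSO)-2-[4-(TBSO)phenyl]-1-benzofuran-4-carboxylate | COC(=O)c1cc(O[Si](C)(C)C(C)(C)C)cc2oc(-c3ccc(O[Si](C)(C)C(C)(C)C)cc3)c(c12)-c1cc(O[Si](C)(C)C(C)(C)C)cc(O[Si](C)(C)C(C)(C)C)c1C(O)c1ccc(OCC=C)cc1 | intermediate
13 | racemic sulfone ester: methyl 3-{2-[(4-allyloxyphenyl)(4-tolylsulfonyl)methyl]-3,5-bis(TBSO)phenyl}-6-(TBSO)-2-[4-(TBSO)phenyl]-1-benzofuran-4-carboxylate | COC(=O)c1cc(O[Si](C)(C)C(C)(C)C)cc2oc(-c3ccc(O[Si](C)(C)C(C)(C)C)cc3)c(c12)-c1cc(O[Si](C)(C)C(C)(C)C)cc(O[Si](C)(C)C(C)(C)C)c1C(c1ccc(OCC=C)cc1)S(=O)(=O)c1ccc(C)cc1 | intermediate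
14 | racemic sulfone alcohol: [3-{2-[(4-allyloxyphenyl)(4-tolylsulfonyl)methyl]-3,5-bis(TBSO)phenyl}-6-(TBSO)-2-[4-(TBSO)phenyl]-1-benzofuran-4-yl]methanol | OCc1cc(O[Si](C)(C)C(C)(C)C)cc2oc(-c3ccc(O[Si](C)(C)C(C)(C)C)cc3)c(c12)-c1cc(O[Si](C)(C)C(C)(C)C)cc(O[Si](C)(C)C(C)(C)C)c1C(c1ccc(OCC=C)cc1)S(=O)(=O)c1ccc(C)cc1 | intermediate
15 | racemic sulfone aldehyde, ring D allyl ether: 3-{2-[(4-allyloxyphenyl)(4-tolylsulfonyl)methyl]-3,5-bis(TBSO)phenyl}-6-(TBSO)-2-[4-(TBSO)phenyl]-1-benzofuran-4-carbaldehyde | O=Cc1cc(O[Si](C)(C)C(C)(C)C)cc2oc(-c3ccc(O[Si](C)(C)C(C)(C)C)cc3)c(c12)-c1cc(O[Si](C)(C)C(C)(C)C)cc(O[Si](C)(C)C(C)(C)C)c1C(c1ccc(OCC=C)cc1)S(=O)(=O)c1ccc(C)cc1 | intermediate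
16 | racemic sulfone aldehyde, ring D phenol free: 3-{2-[(4-hydroxyphenyl)(4-tolylsulfonyl)methyl]-3,5-bis(TBSO)phenyl}-6-(TBSO)-2-[4-(TBSO)phenyl]-1-benzofuran-4-carbaldehyde | O=Cc1cc(O[Si](C)(C)C(C)(C)C)cc2oc(-c3ccc(O[Si](C)(C)C(C)(C)C)cc3)c(c12)-c1cc(O[Si](C)(C)C(C)(C)C)cc(O[Si](C)(C)C(C)(C)C)c1C(c1ccc(O)cc1)S(=O)(=O)c1ccc(C)cc1 | intermediate
17 | quinone methide aldehyde: 3-{2-[(4-oxocyclohexa-2,5-dien-1-ylidene)methyl]-3,5-bis(TBSO)phenyl}-6-(TBSO)-2-[4-(TBSO)phenyl]-1-benzofuran-4-carbaldehyde | O=Cc1cc(O[Si](C)(C)C(C)(C)C)cc2oc(-c3ccc(O[Si](C)(C)C(C)(C)C)cc3)c(c12)-c1cc(O[Si](C)(C)C(C)(C)C)cc(O[Si](C)(C)C(C)(C)C)c1C=C1C=CC(=O)C=C1 | intermediate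
18 | (S)-tetra-O-TBS hopeafuran, ring D phenol free | O=C1c2cc(O[Si](C)(C)C(C)(C)C)cc3oc(-c4ccc(O[Si](C)(C)C(C)(C)C)cc4)c(c23)-c2cc(O[Si](C)(C)C(C)(C)C)cc(O[Si](C)(C)C(C)(C)C)c2[C@@H]1c1ccc(O)cc1 | intermediate
19 | hopeafuran, (S) at Cb | O=C1c2cc(O)cc3oc(-c4ccc(O)cc4)c(c23)-c2cc(O)cc(O)c2[C@@H]1c1ccc(O)cc1 | target

**Step count**

Total: 13 steps. Longest linear sequence: 13 steps (1 to 19; the Grignard reagent 11 is made in the flask of step 7).

**Steps most likely to fail**

Step 12. The carbene may be trapped by Cb of the quinone methide, 17 may oligomerise before it cyclises, or face selection at Cb may be poor. The fallback uses known chemistry and sets out from 15. Deprotonation of the diarylmethyl sulfone with LiN(SiMe3)2 in THF at −78 °C lets the sulfonyl carbanion add to the C4 aldehyde (Julia-type addition) and close the seven-membered ring as the cyclic β-hydroxy sulfone F1. Dess–Martin oxidation gives the cyclic β-keto sulfone F2. Reductive removal of the sulfonyl group with SmI2 in THF–MeOH at −78 °C gives the racemic ketone allyl ether F3. Deallylation with Pd(PPh3)4 and 4-toluenesulfinic acid gives the racemic silylated ketone F4. The enantiomers of F4 are separated by preparative chromatography on a polysaccharide chiral stationary phase; the unwanted (R) enantiomer is racemised with Et3N in CH2Cl2 and recycled. The (S) enantiomer is 18, where the fallback rejoins the route.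

Step 7. The B5 silyl group may migrate from the phenol oxygen to the new alkoxide next to it, or addition to the crowded aldehyde may stall. The fallback sets out from 8. Only the three unchelated phenols are silylated (TBSCl 3.1 equiv, imidazole, CH2Cl2, 0 °C) to give the tris-silyl ether F5, in which the hydrogen-bonded B5 phenol stays free. Addition of 2.5 equiv of 11 (THF, −40 °C) goes through the magnesium phenoxide, which chelates the aldehyde and leaves no silyl group next to the alkoxide, and gives the phenol carbinol F6. Silylation of the phenol in preference to the hindered benzhydrol (TBSCl, imidazole, DMF, 0 °C) gives 12.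

Step 5. The methyl ester may be cleaved, or the formyl group may be degraded, during the BBr3 demethylation. The fallback sets out from 6. Demethylation before the formyl group is present (BBr3, CH2Cl2, −78 to 0 °C) gives the tetraphenol ester F7. Vilsmeier–Haack formylation (POCl3, DMF, MeCN, 0 °C to rt; then aq. NaOAc) of its free resorcinol ring B, the ring most open to electrophiles, para to one hydroxyl group, gives 8.

**Further compounds**

F1 | step 12 | cyclic β-hydroxy sulfone (racemic, diastereomer mixture): seven-membered ring closed, Ca bears OH, Cb bears 4-tolylsulfonyl and 4-allyloxyphenyl | OC1c2cc(O[Si](C)(C)C(C)(C)C)cc3oc(-c4ccc(O[Si](C)(C)C(C)(C)C)cc4)c(c23)-c2cc(O[Si](C)(C)C(C)(C)C)cc(O[Si](C)(C)C(C)(C)C)c2C1(c1ccc(OCC=C)cc1)S(=O)(=O)c1ccc(C)cc1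
F2 | step 12 | cyclic β-keto sulfone (racemic) | O=C1c2cc(O[Si](C)(C)C(C)(C)C)cc3oc(-c4ccc(O[Si](C)(C)C(C)(C)C)cc4)c(c23)-c2cc(O[Si](C)(C)C(C)(C)C)cc(O[Si](C)(C)C(C)(C)C)c2C1(c1ccc(OCC=C)cc1)S(=O)(=O)c1ccc(C)cc1
F3 | step 12 | racemic tetra-O-TBS hopeafuran ring D allyl ether | O=C1c2cc(O[Si](C)(C)C(C)(C)C)cc3oc(-c4ccc(O[Si](C)(C)C(C)(C)C)cc4)c(c23)-c2cc(O[Si](C)(C)C(C)(C)C)cc(O[Si](C)(C)C(C)(C)C)c2C1c1ccc(OCC=C)cc1
F4 | step 12 | racemic tetra-O-TBS hopeafuran, ring D phenol free | O=C1c2cc(O[Si](C)(C)C(C)(C)C)cc3oc(-c4ccc(O[Si](C)(C)C(C)(C)C)cc4)c(c23)-c2cc(O[Si](C)(C)C(C)(C)C)cc(O[Si](C)(C)C(C)(C)C)c2C1c1ccc(O)cc1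
F5 | step 7 | methyl 3-[2-formyl-3-hydroxy-5-(TBSO)phenyl]-6-(TBSO)-2-[4-(TBSO)phenyl]-1-benzofuran-4-carboxylate | COC(=O)c1cc(O[Si](C)(C)C(C)(C)C)cc2oc(-c3ccc(O[Si](C)(C)C(C)(C)C)cc3)c(c12)-c1cc(O[Si](C)(C)C(C)(C)C)cc(O)c1C=O
F6 | step 7 | methyl 3-{2-[(4-allyloxyphenyl)(hydroxy)methyl]-3-hydroxy-5-(TBSO)phenyl}-6-(TBSO)-2-[4-(TBSO)phenyl]-1-benzofuran-4-carboxylate (racemic) | COC(=O)c1cc(O[Si](C)(C)C(C)(C)C)cc2oc(-c3ccc(O[Si](C)(C)C(C)(C)C)cc3)c(c12)-c1cc(O[Si](C)(C)C(C)(C)C)cc(O)c1C(O)c1ccc(OCC=C)cc1
F7 | step 5 | methyl 3-(3,5-dihydroxyphenyl)-6-hydroxy-2-(4-hydroxyphenyl)-1-benzofuran-4-carboxylate | COC(=O)c1cc(O)cc2oc(-c3ccc(O)cc3)c(c12)-c1cc(O)cc(O)c1
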